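The route rests on cutting the O6–C10 bond (acetogenin numbering, C1 = alkyne CH; O6 and O7 sit on C6 and C7). The anti pair C10–O6/C9–Br, beside bridgehead C10 on the two-carbon bridge C8–C9, is the imprint of a bromonium opening. The 1,4-dioxocane ring C (C6, O6, C10–C13, O7, C7) and the tetrahydropyran ring B are therefore closed together, last, by one transannular bromoetherification across oxocene ring A. This single operation makes C10–O and C9–Br, two rings and two stereocentres. The precursor is a monocyclic 7,13-cis (Z)-oxocene carrying C12–Br, the free (6R)-carbinol and an allyl stub. It is made by glycolate alkylation, two chelation-controlled allylations and ring-closing metathesis.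

Key step: step 13

Remark: acetogenin numbering (C1 alkyne CH to C15 ethyl CH3) is used for all intermediates. Ring A = O7, C7–C13; ring B = O6, C6–C10; ring C = C6, O6, C10, C11, C12, C13, O7, C7.

Step 1
Reactants: 1 (R)-1,2-epoxybutane; 2 4-methoxybenzyl alcohol
Product: 3 (2R)-1-[(4-methoxybenzyl)oxy]butan-2-ol
Conditions: NaH (0.2 equiv), 2 (excess), DMF, 60 °C, sealed tube
Reagents that add atoms: none
Why: Base-catalysed SN2 opening of the terminal epoxide by the benzylic alkoxide takes place at the unsubstituted carbon, so the stereocentre of 1 is carried over unchanged as C13 (R).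

Step 2
Reactants: 3 (2R)-1-[(4-methoxybenzyl)oxy]butan-2-ol; 4 bromoacetic acid
Product: 5 {[(2R)-1-(4-methoxybenzyloxy)butan-2-yl]oxy}acetic acid
Conditions: NaH (3 equiv), THF, 0 °C to reflux; then 1 M HCl
Reagents that add atoms: none
Why: Williamson ether synthesis of the secondary sodium alkoxide with the primary bromide of sodium bromoacetate forms the O7–C7 bond without touching C13.

Step 3
Reactants: 5 {[(2R)-1-(4-methoxybenzyloxy)butan-2-yl]oxy}acetic acid; 6 (S)-4-benzyloxazolidin-2-one
Product: 8 (4S)-4-benzyl-3-({[(2R)-1-(4-methoxybenzyloxy)butan-2-yl]oxy}acetyl)oxazolidin-2-one, via mixed pivalic anhydride 7 (not isolated)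
Conditions: t-BuCOCl, Et3N, THF, −20 °C; then LiCl, 6, −20 °C to rt
Reagents that add atoms: pivaloyl chloride, CC(C)(C)C(=O)Cl (its acyl group is carried only by 7)
Why: N-Acylation of the oxazolidinone through the mixed pivalic anhydride (attack at the less hindered glycolyl carbonyl, LiCl-assisted) installs the auxiliary for the Evans-type alkylation.

Step 4
Reactants: 8 N-glycolyl imide; 9 allyl iodide
Product: 10 (4S)-4-benzyl-3-[(2R)-2-{[(2R)-1-(4-methoxybenzyloxy)butan-2-yl]oxy}pent-4-enoyl]oxazolidin-2-one
Conditions: NaN(SiMe3)2, THF, −78 °C; then 9, −78 to −45 °C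
Reagents that add atoms: none
Why: Evans-type asymmetric glycolate alkylation: the chelated Z sodium enolate is allylated on the face opposite to the benzyl group of the auxiliary, which sets C7 as R.

Step 5
Reactants: 10 allylated imide
Product: 11 (2R)-N-methoxy-2-{[(2R)-1-(4-methoxybenzyloxy)butan-2-yl]oxy}-N-methylpent-4-enamide
Conditions: MeNH(OMe)·HCl, AlMe3, CH2Cl2, 0 °C to rt; then H2O
Reagents that add atoms: N,O-dimethylhydroxylamine hydrochloride, CNOC.Cl
Why: Weinreb amide synthesis by aluminium amide transamination cleaves the exocyclic imide carbonyl without epimerising C7 and leaves an acyl group too unreactive to lactonise with the alcohols unmasked next.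

Step 6
Reactants: 11 PMB-protected Weinreb amide
Product: 12 (2R)-2-{[(2R)-1-hydroxybutan-2-yl]oxy}-N-methoxy-N-methylpent-4-enamide
Conditions: DDQ, CH2Cl2/H2O, 0 °C
Reagents that add atoms: none
Why: Oxidative 4-methoxybenzyl ether cleavage with DDQ is selective for the electron-rich benzylic ether and spares the terminal alkene and the amide.

Step 7
Reactants: 12 primary alcohol
Product: 13 (2R)-N-methoxy-N-methyl-2-{[(2R)-1-oxobutan-2-yl]oxy}pent-4-enamide
Conditions: Dess–Martin periodinane, CH2Cl2, 0 °C to rt
Reagents that add atoms: none
Why: Dess–Martin oxidation works under neutral, non-enolising conditions, so the α-alkoxy aldehyde keeps C13 intact.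

Step 8
Reactants: 13 α-alkoxy aldehyde; 14 allyltributylstannane
Product: 15 (2R)-2-{[(3R,4R)-4-hydroxyhept-6-en-3-yl]oxy}-N-methoxy-N-methylpent-4-enamide
Conditions: MgBr2·OEt2 (3 equiv), CH2Cl2, −78 °C; then 14, −78 to −20 °C; then H2O
Reagents that add atoms: none
Why: Chelation-controlled allylstannane addition (Cram chelate model): magnesium ties the aldehyde oxygen to O7 and the allyl group enters past H13 rather than the ethyl group, which sets C12 as R, syn to C13–O.

Step 9
Reactants: 15 diene alcohol
Product: 16 (2R,7R,8R,Z)-8-ethyl-7-hydroxy-N-methoxy-N-methyl-3,4,7,8-tetrahydro-2H-oxocine-2-carboxamide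
Conditions: second-generation Grubbs catalyst (5 mol %), CH2Cl2 (2 mM), 40 °C
Reagents that add atoms: none
Why: Ring-closing metathesis of the two terminal alkenes, helped by the gauche preference of the vicinal C12–O/C13–O bonds, gives ring A, whose size allows only the Z alkene.

Step 10
Reactants: 16 hydroxy oxocene
Product: 17 (2R,7S,8R,Z)-7-bromo-8-ethyl-N-methoxy-N-methyl-3,4,7,8-tetrahydro-2H-oxocine-2-carboxamide
Conditions: CBr4, P(n-C8H17)3, toluene, 70 °C
Reagents that add atoms: carbon tetrabromide, BrC(Br)(Br)Br
Why: Appel-type bromination: bromide displaces the alkoxyphosphonium group in an SN2 process, which inverts C12 from R to S, and the bulky trialkylphosphine in an apolar solvent keeps elimination and oxygen participation down.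

Step 11
Reactants: 17 bromo oxocene Weinreb amide
Product: 18 (2R,7S,8R,Z)-7-bromo-8-ethyl-3,4,7,8-tetrahydro-2H-oxocine-2-carbaldehyde
Conditions: i-Bu2AlH, THF, −78 °C; then H2O
Reagents that add atoms: none
Why: Partial reduction of the Weinreb amide stops at the aldehyde oxidation level because the chelated adduct collapses only on hydrolysis, and the secondary bromide and the alkene are inert at this temperature.

Step 12
Reactants: 18 oxocene carbaldehyde; 14 allyltributylstannane
Product: 19 (1R)-1-[(2R,7S,8R,Z)-7-bromo-8-ethyl-3,4,7,8-tetrahydro-2H-oxocin-2-yl]but-3-en-1-ol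
Conditions: MgBr2·OEt2 (3 equiv), CH2Cl2, −78 °C; then 14, −78 to −20 °C; then H2O
Reagents that add atoms: none
Why: Second chelation-controlled allylstannane addition: magnesium bridges the aldehyde oxygen and ring oxygen O7, the allyl group enters past H7, and C6 results as R, syn to C7–O.

Step 13
Reactants: 19 oxocene homoallylic alcohol
Product: 21 8-allyl-4,10-dibromo-3-ethyl-2,7-dioxabicyclo[4.2.2]decane (acetogenin centres 6R,7R,9S,10S,12S,13R), via bromonium ion 20 (not isolated)
Conditions: N-bromosuccinimide (1.0 equiv), (CF3)2CHOH, 4 Å molecular sieves, 0 °C, dark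
Reagents that add atoms: N-bromosuccinimide, O=C1CCC(=O)N1Br
Why: N-Bromosuccinimide transfers Br+ reversibly to the strained cis C9=C10 alkene; only bromonium ion 20, with bromine on the face opposite to the C6 carbinol, can be reached from behind by O6, which attacks C10, and succinimide anion takes the proton. The closest known reaction type is transannular haloetherification of a medium-ring alkenol, the presumed biogenetic route to bridged bromoethers of this family. The one new C–O bond closes ring B in a 6-endo mode through a boat and ring C in an 8-exo mode, C9 and its bromine staying outside ring C. C10 (S) is set by the tether, since O6 hangs from the fixed C6/C7 centres over one face of ring A only, and C9 (S) by the obligatory anti opening of a bromonium ion derived from a Z alkene. Chemoselectivity over the allyl group comes from the higher nucleophilicity of the 1,2-disubstituted ring alkene and from the fact that O6 could trap an allyl bromonium ion only as an oxetane or in a slow 5-endo mode. Regioselectivity for C10 over the intrinsically easier 5-exo attack at C9 is the weak point: the resident C12 bromine lies on the same face as the bromonium bromine, so leaving bromine on C10 would build a syn-1,3-dibromide whereas the 6-endo mode moves it to the remote C9, and the exactly antiperiplanar Br–C9–C10–O6 array of the bicyclo[4.2.2] boat together with the loose, cation-like opening in hexafluoropropan-2-ol lowers the penalty of endo closure.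

Step 14
Reactants: 21 allyl dibromo bicycle; 22 (E)-crotonaldehyde
Product: 23 (E)-4-[4,10-dibromo-3-ethyl-2,7-dioxabicyclo[4.2.2]decan-8-yl]but-2-enal (centres as in 21)
Conditions: 22 (excess), second-generation Hoveyda–Grubbs catalyst (5 mol %), CH2Cl2, 40 °C
Reagents that add atoms: none
Why: Olefin cross-metathesis of the now only alkene, a terminal one, with an electron-poor partner is selective for the cross product and gives the thermodynamically preferred E enal.

Step 15
Reactants: 23 bicyclic enal
Product: 24 target, 4,10-dibromo-3-ethyl-8-[(E)-pent-2-en-4-ynyl]-2,7-dioxabicyclo[4.2.2]decane (6R,7R,9S,10S,12S,13R)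
Conditions: Me3SiCHN2, LiN(i-Pr)2, THF, −78 °C; then 23, −78 to 0 °C; then H2O
Reagents that add atoms: (trimethylsilyl)diazomethane, C[Si](C)(C)C=[N+]=[N-]
Why: Colvin homologation with lithiated trimethylsilyldiazomethane converts the aldehyde into the terminal alkyne at low temperature without touching the E alkene or the two secondary bromides.

Compound list
1 | (R)-1,2-epoxybutane | CC[C@@H]1CO1 | starting material
2 | 4-methoxybenzyl alcohol | COc1ccc(CO)cc1 | starting material
3 | (2R)-1-[(4-methoxybenzyl)oxy]butan-2-ol | CC[C@@H](O)COCc1ccc(OC)cc1 | intermediate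
4 | bromoacetic acid | OC(=O)CBr | starting material
5 | {[(2R)-1-(4-methoxybenzyloxy)butan-2-yl]oxy}acetic acid | CC[C@@H](OCC(=O)O)COCc1ccc(OC)cc1 | intermediate
6 | (S)-4-benzyloxazolidin-2-one | O=C1N[C@@H](Cc2ccccc2)CO1 | starting material
7 | mixed pivalic anhydride of 5 (not isolated) | CC[C@@H](OCC(=O)OC(=O)C(C)(C)C)COCc1ccc(OC)cc1 | intermediate
8 | N-glycolyl imide | CC[C@@H](OCC(=O)N1C(=O)OC[C@@H]1Cc1ccccc1)COCc1ccc(OC)cc1 | intermediate
9 | allyl iodide | C=CCI | starting material
10 | (7R)-allylated imide | CC[C@@H](O[C@H](CC=C)C(=O)N1C(=O)OC[C@@H]1Cc1ccccc1)COCc1ccc(OC)cc1 | intermediate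
11 | PMB-protected Weinreb amide | CC[C@@H](O[C@H](CC=C)C(=O)N(C)OC)COCc1ccc(OC)cc1 | intermediate
12 | primary alcohol | CC[C@@H](O[C@H](CC=C)C(=O)N(C)OC)CO | intermediate
13 | C12 aldehyde | CC[C@@H](O[C@H](CC=C)C(=O)N(C)OC)C=O | intermediate
14 | allyltributylstannane | C=CC[Sn](CCCC)(CCCC)CCCC | starting material
15 | (7R,12R,13R)-diene alcohol | CC[C@@H](O[C@H](CC=C)C(=O)N(C)OC)[C@H](O)CC=C | intermediate
16 | (7R,12R,13R)-hydroxy (Z)-oxocene Weinreb amide | CC[C@H]1O[C@@H](C(=O)N(C)OC)C/C=C\C[C@H]1O | intermediate
17 | (7R,12S,13R)-bromo (Z)-oxocene Weinreb amide | CC[C@H]1O[C@@H](C(=O)N(C)OC)C/C=C\C[C@@H]1Br | intermediate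
18 | bromo oxocene carbaldehyde | CC[C@H]1O[C@@H](C=O)C/C=C\C[C@@H]1Br | intermediate
19 | (6R,7R,12S,13R)-oxocene homoallylic alcohol | CC[C@H]1O[C@@H]([C@H](O)CC=C)C/C=C\C[C@@H]1Br | intermediate
20 | C9/C10 bromonium ion, bromine anti to C6 (not isolated) | CC[C@H]1O[C@@H]([C@H](O)CC=C)C[C@@H]2[Br+][C@@H]2C[C@@H]1Br | intermediate
21 | 8-allyl-4,10-dibromo-3-ethyl-2,7-dioxabicyclo[4.2.2]decane | C=CC[C@H]1O[C@H]2C[C@H](Br)[C@@H](CC)O[C@@H]1C[C@@H]2Br | intermediate
22 | (E)-crotonaldehyde | C/C=C/C=O | starting material
23 | bicyclic (E)-enal | O=C/C=C/C[C@H]1O[C@H]2C[C@H](Br)[C@@H](CC)O[C@@H]1C[C@@H]2Br | intermediate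
24 | target | C#C/C=C/C[C@H]1O[C@H]2C[C@H](Br)[C@@H](CC)O[C@@H]1C[C@@H]2Br | target

Total step count: 15. Longest linear sequence: 15 steps (1 to 24).

Steps most likely to fail

1. Step 13.
- What may go wrong: O6 captures the bromonium ion at C9 in the geometrically easier 5-exo mode, ring oxygen O7 intercepts the ion across the ring, or the allyl group is brominated as well.
- Fallback (sets out from 18, comes back at 21): the roles are reversed so that bromide is the external nucleophile. Non-chelating allylation of 18 with 14 (BF3·OEt2, CH2Cl2, −78 °C, Felkin–Anh control) should give the (6S)-epimeric homoallylic alcohol F1. Hydroxyl-directed epoxidation (VO(acac)2, t-BuOOH, CH2Cl2) should place the oxirane on the alkene face that carries C6, giving the epoxy alcohol F2. Treatment with (CF3SO2)2O and 2,6-di-tert-butylpyridine at −78 °C should give the triflate F3. Its oxirane oxygen displaces the triflate at C6 with inversion (5-exo-tet) to give the bridged epoxonium ion F4. Bu4NBr then opens this ion from the free face at the ring-fusion carbon C9, the ring-enlarging mode known from tetrahydrofuran-to-tetrahydropyran expansions. This should give 21 with the same six centres, and the exo bias of a tethered oxygen no longer applies.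

2. Step 10.
- What may go wrong: ring oxygen O7 takes part in the departure of the phosphonium group (retention or ring contraction), or E2 loss towards C11 competes at 70 °C.
- Fallback (sets out from 16, comes back at 17): activation and displacement are separated. ClCH2SO2Cl and 2,6-lutidine in CH2Cl2 at 0 °C should give the isolable chloromethanesulfonate F5. This is then displaced by soluble bromide (Bu4NBr, toluene, 40 °C) in a clean SN2 inversion under milder, phosphine-free conditions.

3. Step 12.
- What may go wrong: the hindered ring oxygen chelates only weakly, so the open Felkin–Anh pathway erodes the facial selectivity, and the aldehyde may epimerise at C7 on the Lewis acid.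
- Fallback (sets out from 17, comes back at 19): carbon is added first and the centre is set by hydride. AllylMgBr on the Weinreb amide 17 (THF, −78 °C) should give the allyl ketone F6. LiBH(s-Bu)3 (THF, −78 °C) then reduces it under Felkin–Anh control, which for hydride delivery gives the same (6R), syn carbinol 19.

Further compounds
F1 | step 13 | (6S)-epimer of 19 | CC[C@H]1O[C@@H]([C@@H](O)CC=C)C/C=C\C[C@@H]1Br
F2 | step 13 | (6S,9R,10S)-9,10-epoxy alcohol, oxirane on the face of C6 | CC[C@H]1O[C@@H]([C@@H](O)CC=C)C[C@H]2O[C@H]2C[C@@H]1Br
F3 | step 13 | C6 triflate of F2 | CC[C@H]1O[C@@H]([C@@H](OS(=O)(=O)C(F)(F)F)CC=C)C[C@H]2O[C@H]2C[C@@H]1Br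
F4 | step 13 | bridged epoxonium ion (O bonded to C6, C9 and C10) | C=CC[C@H]1[O+]2[C@H]3C[C@H](Br)[C@@H](CC)O[C@@H]1C[C@@H]23
F5 | step 10 | C12 chloromethanesulfonate of 16 | CC[C@H]1O[C@@H](C(=O)N(C)OC)C/C=C\C[C@H]1OS(=O)(=O)CCl
F6 | step 12 | oxocenyl allyl ketone | CC[C@H]1O[C@@H](C(=O)CC=C)C/C=C\C[C@@H]1Br
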